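**Plan** (cembrane-type locants: C1 = ring carbon bearing C15 of the 2-acetoxyprop-2-yl group; C3=C4 Z-olefin; C7–C8 oxirane; C10 = ring CH–OAc; C11=C12 E-olefin)
Retrosynthesis: remove the C15 acetate, open the oxirane to a C7 mesylate and C8 tertiary alcohol (C8–O displaces at C7 with inversion), and take C10–OAc back to a C10 ketone. Then cut the 14-membered ring at C8–C9: the C8 and C10 oxygens stand 1,3 across C9, so this is an aldol bond, and the vicinal C7 oxygen (as PMB ether) makes C8 a chelating α-alkoxy methyl ketone. The open chain is cut at C10–C11 (vinyllithium acylation), C1–C2 (Evans alkylation), C5–C6 (ketone enolate alkylation) and C3=C4 (Still–Gennari).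
Forward: a C11–C15 vinyl iodide imide and a C2–C8 Z-allylic bromide are joined, C15 becomes the dimethylcarbinol, the C9–C10 chloroacetyl unit is added, and the carbocycle forms in one step when a samarium enolate at C9 adds to the C8 ketone. The oxirane is the last ring to close.
Stereochemistry: C1 by Evans alkylation; C7 by CBS reduction (R, inverted to S on oxirane closure); C8 from C7 by chelation control in the ring closure; C10 from C8 by syn-selective chelate reduction; 3Z by Still–Gennari olefination; 11E by syn-carboalumination.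

Key step: step 16

Assumption: phosphonate 9 is treated as a purchasable Still–Gennari reagent; otherwise it comes from C-methylation of the commercial bis(trifluoroethyl) phosphonoacetate.

Step 1
Reactants: 1 hex-5-yn-1-ol
Product: 3 (E)-6-iodo-5-methylhex-5-en-1-ol, via alkenylalane 2 (not isolated)
Conditions: AlMe3 (3 equiv), Cp2ZrCl2 (0.25 equiv), CH2Cl2, 0 °C → rt; then I2, THF, −30 → 0 °C; aq. potassium sodium tartrate
Reagents that add atoms: trimethylaluminium C[Al](C)C; iodine II
Why: Negishi zirconium-catalysed carboalumination adds Me–Al syn across the terminal alkyne with methyl at the internal carbon, and iodinolysis of the C–Al bond with retention gives the E-trisubstituted vinyl iodide that becomes C11=C12.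

Step 2
Reactants: 3 (E)-6-iodo-5-methylhex-5-en-1-ol
Product: 4 (E)-6-iodo-5-methylhex-5-enoic acid
Conditions: TEMPO (0.2 equiv), PhI(OAc)2 (2.2 equiv), MeCN/H2O 1:1, rt
Reagents that add atoms: water O
Why: TEMPO/PhI(OAc)2 oxidation takes the primary alcohol through the aldehyde hydrate to the acid and leaves the vinyl iodide untouched.

Step 3
Reactants: 4 (E)-6-iodo-5-methylhex-5-enoic acid; 5 (S)-4-benzyloxazolidin-2-one
Product: 7 (S)-4-benzyl-3-[(E)-6-iodo-5-methylhex-5-enoyl]oxazolidin-2-one, via mixed anhydride 6 (not isolated)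
Conditions: t-BuCOCl, Et3N, THF, −20 °C; then 5, LiCl, −20 °C → rt
Reagents that add atoms: none
Why: Mixed-anhydride N-acylation of the oxazolidinone (LiCl/Et3N variant) installs the Evans auxiliary under conditions that do not affect the vinyl iodide.

Step 4
Reactants: 8 (tert-butyldimethylsilyloxy)acetaldehyde; 9 ethyl 2-[bis(2,2,2-trifluoroethoxy)phosphoryl]propanoate
Product: 10 ethyl (Z)-4-(tert-butyldimethylsilyloxy)-2-methylbut-2-enoate
Conditions: KN(SiMe3)2, 18-crown-6, THF, −78 °C
Reagents that add atoms: none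
Why: Still–Gennari olefination, in which the electron-poor phosphonate under dissociating conditions eliminates rapidly from the kinetic adduct, should give the Z-α-methyl enoate that becomes C3=C4.

Step 5
Reactants: 10 ethyl (Z)-4-(tert-butyldimethylsilyloxy)-2-methylbut-2-enoate
Product: 11 (Z)-4-(tert-butyldimethylsilyloxy)-2-methylbut-2-en-1-ol
Conditions: i-Bu2AlH (2.5 equiv), CH2Cl2, −78 °C; aq. potassium sodium tartrate
Reagents that add atoms: none
Why: 1,2-Reduction of the enoate by the aluminium hydride gives the allylic alcohol without change of olefin geometry or loss of the silyl ether.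

Step 6
Reactants: 11 (Z)-4-(tert-butyldimethylsilyloxy)-2-methylbut-2-en-1-ol
Product: 12 [(Z)-4-bromo-3-methylbut-2-enyl]oxy(tert-butyl)dimethylsilane
Conditions: CBr4, PPh3, CH2Cl2, 0 °C
Reagents that add atoms: tetrabromomethane BrC(Br)(Br)Br
Why: Appel bromination of the primary allylic alcohol goes by SN2 displacement of the alkoxyphosphonium ion, so neither allylic transposition nor Z/E isomerisation is expected.

Step 7
Reactants: 12 [(Z)-4-bromo-3-methylbut-2-enyl]oxy(tert-butyl)dimethylsilane; 13 3,3-dimethoxybutan-2-one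
Product: 15 (Z)-8-(tert-butyldimethylsilyloxy)-2,2-dimethoxy-6-methyloct-6-en-3-one, via lithium enolate 14 (not isolated)
Conditions: LiN(i-Pr)2, THF, −78 °C; then 12, DMPU, −78 → −20 °C
Reagents that add atoms: none
Why: Ketone enolate alkylation: 13 has a single enolisable position, and its lithium enolate should displace the reactive primary allylic bromide to form C5–C6, bringing in C7 as a ketone and C8 as a masked ketone.

Step 8
Reactants: 15 (Z)-8-(tert-butyldimethylsilyloxy)-2,2-dimethoxy-6-methyloct-6-en-3-one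
Product: 16 (3R,6Z)-8-(tert-butyldimethylsilyloxy)-2,2-dimethoxy-6-methyloct-6-en-3-ol
Conditions: (S)-2-methyl-CBS-oxazaborolidine (0.2 equiv), catecholborane (1.5 equiv), toluene, −78 → −40 °C; MeOH, aq. NaHCO3
Reagents that add atoms: none
Why: Corey–Bakshi–Shibata reduction, with the quaternary ketal carbon as the large group and the unbranched chain as the small group, should give the R carbinol at C7 with the (S)-catalyst; catecholborane does not hydroborate the olefin at this temperature.

Step 9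
Reactants: 16 (3R,6Z)-8-(tert-butyldimethylsilyloxy)-2,2-dimethoxy-6-methyloct-6-en-3-ol
Product: 17 tert-butyl{[(2Z,6R)-7,7-dimethoxy-6-(4-methoxybenzyloxy)-3-methyloct-2-enyl]oxy}dimethylsilane
Conditions: NaH, 4-methoxybenzyl chloride, Bu4NI (cat.), DMF, 0 °C → rt
Reagents that add atoms: 4-methoxybenzyl chloride COc1ccc(CCl)cc1
Why: Williamson etherification puts a chelating and oxidatively removable PMB ether on the C7 oxygen.

Step 10
Reactants: 17 tert-butyl{[(2Z,6R)-7,7-dimethoxy-6-(4-methoxybenzyloxy)-3-methyloct-2-enyl]oxy}dimethylsilane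
Product: 18 (2Z,6R)-7,7-dimethoxy-6-(4-methoxybenzyloxy)-3-methyloct-2-en-1-ol
Conditions: Bu4NF, THF, 0 °C → rt
Reagents that add atoms: none
Why: Fluoride-mediated desilylation cleaves the primary silyl ether while ketal and PMB ether are inert.

Step 11
Reactants: 18 (2Z,6R)-7,7-dimethoxy-6-(4-methoxybenzyloxy)-3-methyloct-2-en-1-ol
Product: 19 1-{[(3R,6Z)-8-bromo-2,2-dimethoxy-6-methyloct-6-en-3-yl]oxymethyl}-4-methoxybenzene
Conditions: CBr4, PPh3, 2,6-lutidine, CH2Cl2, −20 → 0 °C
Reagents that add atoms: tetrabromomethane BrC(Br)(Br)Br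
Why: Appel bromination as in step 6 gives the Z-allylic bromide for C1–C2 bond formation, with the pyridine base guarding the ketal against adventitious acid.

Step 12
Reactants: 7 (S)-4-benzyl-3-[(E)-6-iodo-5-methylhex-5-enoyl]oxazolidin-2-one; 19 1-{[(3R,6Z)-8-bromo-2,2-dimethoxy-6-methyloct-6-en-3-yl]oxymethyl}-4-methoxybenzene
Product: 21 (S)-4-benzyl-3-[(2R,4Z,8R)-2-[(E)-4-iodo-3-methylbut-3-enyl]-9,9-dimethoxy-8-(4-methoxybenzyloxy)-5-methyldec-4-enoyl]oxazolidin-2-one, via sodium enolate 20 (not isolated)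
Conditions: NaN(SiMe3)2, THF, −78 °C; then 19, −78 → −40 °C
Reagents that add atoms: none
Why: Evans asymmetric alkylation: the chelated Z-sodium enolate is attacked by the allylic bromide on the face opposite the benzyl group, which should set C1 as R.

Step 13
Reactants: 21 (S)-4-benzyl-3-[(2R,4Z,8R)-2-[(E)-4-iodo-3-methylbut-3-enyl]-9,9-dimethoxy-8-(4-methoxybenzyloxy)-5-methyldec-4-enoyl]oxazolidin-2-one
Product: 22 S-ethyl (2R,4Z,8R)-2-[(E)-4-iodo-3-methylbut-3-enyl]-9,9-dimethoxy-8-(4-methoxybenzyloxy)-5-methyldec-4-enethioate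
Conditions: EtSH, n-BuLi, THF, 0 °C → rt
Reagents that add atoms: ethanethiol CCS
Why: Lithium ethanethiolate attacks the exocyclic imide carbonyl selectively (Damon–Coppola auxiliary cleavage) and releases the oxazolidinone without epimerising C1.

Step 14
Reactants: 22 S-ethyl (2R,4Z,8R)-2-[(E)-4-iodo-3-methylbut-3-enyl]-9,9-dimethoxy-8-(4-methoxybenzyloxy)-5-methyldec-4-enethioate
Product: 23 (3R,5Z,9R)-3-[(E)-4-iodo-3-methylbut-3-enyl]-10,10-dimethoxy-9-(4-methoxybenzyloxy)-2,6-dimethylundec-5-en-2-ol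
Conditions: MeMgBr (4 equiv), THF, −20 → 0 °C
Reagents that add atoms: methylmagnesium bromide C[Mg]Br
Why: Double Grignard addition to the thioester (the ketone intermediate is more electrophilic than the thioester) builds the C15 dimethylcarbinol, while ketal, PMB ether and vinyl iodide do not react with MeMgBr.

Step 15
Reactants: 23 (3R,5Z,9R)-3-[(E)-4-iodo-3-methylbut-3-enyl]-10,10-dimethoxy-9-(4-methoxybenzyloxy)-2,6-dimethylundec-5-en-2-ol; 24 2-chloro-N-methoxy-N-methylacetamide
Product: 27 (3E,7R,9Z,13R)-1-chloro-7-(2-hydroxypropan-2-yl)-13-(4-methoxybenzyloxy)-4,10-dimethylpentadeca-3,9-diene-2,14-dione, via vinyllithium 25 (not isolated), via ketal chloroenone 26 (not isolated)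
Conditions: t-BuLi (3.1 equiv), Et2O, −78 °C; then 24, −78 → −40 °C; then 1 M HCl, THF, 0 °C → rt
Reagents that add atoms: water O
Why: Iodine–lithium exchange with retention of the E geometry, then Weinreb amide acylation whose chelated tetrahedral adduct prevents over-addition; the acidic work-up releases the chloromethyl enone and hydrolyses the dimethyl ketal to the C8 methyl ketone.

Step 16
Reactants: 27 (3E,7R,9Z,13R)-1-chloro-7-(2-hydroxypropan-2-yl)-13-(4-methoxybenzyloxy)-4,10-dimethylpentadeca-3,9-diene-2,14-dione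
Product: 29 (1R,3Z,7R,8R,11E)-8,15-dihydroxy-7-(4-methoxybenzyloxy)cembra-3,11-dien-10-one, via samarium enolate 28 (not isolated)
Conditions: SmI2 (2.5 equiv, 0.1 M in THF), −78 °C, slow addition of 27 in THF (final about 0.002 M); then sat. aq. NH4Cl
Reagents that add atoms: none
Why: Divalent samarium transfers two electrons to the C9–Cl bond and gives the trivalent samarium enolate 28 regiospecifically at C9 (no base is present, so neither the γ-positions of the enone nor C7 is deprotonated), and this enolate adds to the C8 methyl ketone; the closest known reaction type is the SmI2-promoted intramolecular Reformatsky (aldol) cyclisation of α-halo carbonyl compounds, which is established for medium and large rings under high dilution. The closure is a 14-(enolendo)-exo-trig aldol that forms C8–C9 and the carbocycle in one event. The new quaternary stereocentre C8 is controlled by C7: the oxophilic samarium binds the C8 carbonyl oxygen and the C7 PMB-ether oxygen in a five-membered chelate, the enolate attacks the face anti to the C6 chain (Cram-chelate sense), and the 7R,8R aldol should result. The step needs C–Cl reduction ahead of the enone and the α-alkoxy ketone, ring closure ahead of oligomerisation, and chelation-controlled facial selectivity; these are secured by the much faster reduction of α-halo ketones at −78 °C without additive, by slow addition to high dilution, and by an ether instead of a silyl ether at C7. The aldolate stays bound to samarium at low temperature, which should suppress retro-aldol cleavage until the quench.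

Step 17
Reactants: 29 (1R,3Z,7R,8R,11E)-8,15-dihydroxy-7-(4-methoxybenzyloxy)cembra-3,11-dien-10-one
Product: 31 (1R,3Z,7R,8R,10S,11E)-7-(4-methoxybenzyloxy)cembra-3,11-diene-8,10,15-triol, via boron chelate 30 (not isolated)
Conditions: Et2BOMe (1.3 equiv), THF/MeOH 4:1, −78 °C; NaBH4, −78 °C; then MeOH, repeated evaporation
Reagents that add atoms: none
Why: Narasaka–Prasad reduction: the C8 hydroxyl and the C10 carbonyl form a six-membered diethylboron chelate, and external axial hydride attack should give the 8,10-syn diol (C10 S) by 1,2-reduction that leaves C11=C12 in place.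

Step 18
Reactants: 31 (1R,3Z,7R,8R,10S,11E)-7-(4-methoxybenzyloxy)cembra-3,11-diene-8,10,15-triol
Product: 32 (1R,3Z,7R,8R,10S,11E)-8,15-dihydroxy-7-(4-methoxybenzyloxy)cembra-3,11-dien-10-yl acetate
Conditions: Ac2O (1.5 equiv), pyridine, DMAP (0.05 equiv), CH2Cl2, 0 °C
Reagents that add atoms: acetic anhydride CC(=O)OC(C)=O
Why: DMAP-catalysed acylation distinguishes the secondary allylic C10 hydroxyl from the two tertiary hydroxyls at C8 and C15.

Step 19
Reactants: 32 (1R,3Z,7R,8R,10S,11E)-8,15-dihydroxy-7-(4-methoxybenzyloxy)cembra-3,11-dien-10-yl acetate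
Product: 33 (1R,3Z,7R,8R,10S,11E)-7,8,15-trihydroxycembra-3,11-dien-10-yl acetate
Conditions: DDQ (1.3 equiv), CH2Cl2/pH 7 phosphate buffer 10:1, 0 °C
Reagents that add atoms: none
Why: Oxidative PMB cleavage (hydride abstraction by DDQ, then hydrolysis of the oxocarbenium ion in the wet medium) frees the C7 hydroxyl without oxidising the allylic acetate or the olefins.

Step 20
Reactants: 33 (1R,3Z,7R,8R,10S,11E)-7,8,15-trihydroxycembra-3,11-dien-10-yl acetate
Product: 35 (1R,3Z,7S,8R,10S,11E)-7,8-epoxy-15-hydroxycembra-3,11-dien-10-yl acetate, via hydroxy mesylate 34 (not isolated)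
Conditions: MeSO2Cl, Et3N, CH2Cl2, −10 °C; then DBU, rt
Reagents that add atoms: none
Why: Sulfonylation of the only secondary hydroxyl, then intramolecular Williamson (3-exo-tet) displacement by the C8 hydroxyl with inversion at C7, should give the 7S,8R oxirane with C6 and C9 cis; the non-nucleophilic amidine base spares the acetate.

Step 21
Reactants: 35 (1R,3Z,7S,8R,10S,11E)-7,8-epoxy-15-hydroxycembra-3,11-dien-10-yl acetate
Product: 36 (1R,3Z,7S,8R,10S,11E)-7,8-epoxycembra-3,11-diene-10,15-diyl diacetate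
Conditions: Ac2O, DMAP, Et3N, CH2Cl2, rt → 35 °C
Reagents that add atoms: acetic anhydride CC(=O)OC(C)=O
Why: DMAP-catalysed acetylation of the remaining tertiary C15 hydroxyl runs under basic conditions that do not open the trisubstituted oxirane.

**Compound list**
1 | hex-5-yn-1-ol | C#CCCCCO | starting material
2 | (E)-dimethyl[6-(dimethylalumanyloxy)-2-methylhex-1-enyl]alumane (alkenylalane) | C[Al](C)/C=C(\C)CCCCO[Al](C)C | intermediate
3 | (E)-6-iodo-5-methylhex-5-en-1-ol | I/C=C(\C)CCCCO | intermediate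
4 | (E)-6-iodo-5-methylhex-5-enoic acid | I/C=C(\C)CCCC(=O)O | intermediate
5 | (S)-4-benzyloxazolidin-2-one | O=C1N[C@@H](Cc2ccccc2)CO1 | starting material
6 | (E)-6-iodo-5-methylhex-5-enoic pivalic anhydride (mixed anhydride) | I/C=C(\C)CCCC(=O)OC(=O)C(C)(C)C | intermediate
7 | (S)-4-benzyl-3-[(E)-6-iodo-5-methylhex-5-enoyl]oxazolidin-2-one | I/C=C(\C)CCCC(=O)N1[C@@H](Cc2ccccc2)COC1=O | intermediate
8 | (tert-butyldimethylsilyloxy)acetaldehyde | CC(C)(C)[Si](C)(C)OCC=O | starting material
9 | ethyl 2-[bis(2,2,2-trifluoroethoxy)phosphoryl]propanoate | CCOC(=O)C(C)P(=O)(OCC(F)(F)F)OCC(F)(F)F | starting material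
10 | ethyl (Z)-4-(tert-butyldimethylsilyloxy)-2-methylbut-2-enoate | CC(C)(C)[Si](C)(C)OC/C=C(/C)C(=O)OCC | intermediate
11 | (Z)-4-(tert-butyldimethylsilyloxy)-2-methylbut-2-en-1-ol | CC(C)(C)[Si](C)(C)OC/C=C(/C)CO | intermediate
12 | [(Z)-4-bromo-3-methylbut-2-enyl]oxy(tert-butyl)dimethylsilane | CC(C)(C)[Si](C)(C)OC/C=C(/C)CBr | intermediate
13 | 3,3-dimethoxybutan-2-one | CC(=O)C(C)(OC)OC | starting material
14 | lithium 3,3-dimethoxybut-1-en-2-olate (lithium enolate) | C=C(O[Li])C(C)(OC)OC | intermediate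
15 | (Z)-8-(tert-butyldimethylsilyloxy)-2,2-dimethoxy-6-methyloct-6-en-3-one | CC(C)(C)[Si](C)(C)OC/C=C(/C)CCC(=O)C(C)(OC)OC | intermediate
16 | (3R,6Z)-8-(tert-butyldimethylsilyloxy)-2,2-dimethoxy-6-methyloct-6-en-3-ol | CC(C)(C)[Si](C)(C)OC/C=C(/C)CC[C@@H](O)C(C)(OC)OC | intermediate
17 | tert-butyl{[(2Z,6R)-7,7-dimethoxy-6-(4-methoxybenzyloxy)-3-methyloct-2-enyl]oxy}dimethylsilane | CC(C)(C)[Si](C)(C)OC/C=C(/C)CC[C@@H](OCc1ccc(OC)cc1)C(C)(OC)OC | intermediate
18 | (2Z,6R)-7,7-dimethoxy-6-(4-methoxybenzyloxy)-3-methyloct-2-en-1-ol | OC/C=C(/C)CC[C@@H](OCc1ccc(OC)cc1)C(C)(OC)OC | intermediate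
19 | 1-{[(3R,6Z)-8-bromo-2,2-dimethoxy-6-methyloct-6-en-3-yl]oxymethyl}-4-methoxybenzene | BrC/C=C(/C)CC[C@@H](OCc1ccc(OC)cc1)C(C)(OC)OC | intermediate
20 | sodium Z-enolate of imide 7 | I/C=C(\C)CC/C=C(\O[Na])N1[C@@H](Cc2ccccc2)COC1=O | intermediate
21 | (S)-4-benzyl-3-[(2R,4Z,8R)-2-[(E)-4-iodo-3-methylbut-3-enyl]-9,9-dimethoxy-8-(4-methoxybenzyloxy)-5-methyldec-4-enoyl]oxazolidin-2-one | I/C=C(\C)CC[C@@H](C(=O)N1[C@@H](Cc2ccccc2)COC1=O)C/C=C(/C)CC[C@@H](OCc3ccc(OC)cc3)C(C)(OC)OC | intermediate
22 | S-ethyl (2R,4Z,8R)-2-[(E)-4-iodo-3-methylbut-3-enyl]-9,9-dimethoxy-8-(4-methoxybenzyloxy)-5-methyldec-4-enethioate | I/C=C(\C)CC[C@@H](C(=O)SCC)C/C=C(/C)CC[C@@H](OCc1ccc(OC)cc1)C(C)(OC)OC | intermediate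
23 | (3R,5Z,9R)-3-[(E)-4-iodo-3-methylbut-3-enyl]-10,10-dimethoxy-9-(4-methoxybenzyloxy)-2,6-dimethylundec-5-en-2-ol | I/C=C(\C)CC[C@@H](C(C)(C)O)C/C=C(/C)CC[C@@H](OCc1ccc(OC)cc1)C(C)(OC)OC | intermediate
24 | 2-chloro-N-methoxy-N-methylacetamide | ClCC(=O)N(C)OC | starting material
25 | C11 vinyllithium and C15 lithium alkoxide derived from 23 | [Li]/C=C(\C)CC[C@@H](C(C)(C)O[Li])C/C=C(/C)CC[C@@H](OCc1ccc(OC)cc1)C(C)(OC)OC | intermediate
26 | (3E,7R,9Z,13R)-1-chloro-7-(2-hydroxypropan-2-yl)-14,14-dimethoxy-13-(4-methoxybenzyloxy)-4,10-dimethylpentadeca-3,9-dien-2-one | ClCC(=O)/C=C(\C)CC[C@@H](C(C)(C)O)C/C=C(/C)CC[C@@H](OCc1ccc(OC)cc1)C(C)(OC)OC | intermediate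
27 | (3E,7R,9Z,13R)-1-chloro-7-(2-hydroxypropan-2-yl)-13-(4-methoxybenzyloxy)-4,10-dimethylpentadeca-3,9-diene-2,14-dione | ClCC(=O)/C=C(\C)CC[C@@H](C(C)(C)O)C/C=C(/C)CC[C@@H](OCc1ccc(OC)cc1)C(C)=O | intermediate
28 | trivalent samarium enolate (C9=C10–O–SmI2) of 27 | C=C(O[Sm](I)I)/C=C(\C)CC[C@@H](C(C)(C)O)C/C=C(/C)CC[C@@H](OCc1ccc(OC)cc1)C(C)=O | intermediate
29 | (1R,3Z,7R,8R,11E)-8,15-dihydroxy-7-(4-methoxybenzyloxy)cembra-3,11-dien-10-one | O=C1/C=C(\C)CC[C@@H](C(C)(C)O)C/C=C(/C)CC[C@@H](OCc2ccc(OC)cc2)[C@](C)(O)C1 | intermediate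
30 | 8-O-diethylboryl chelate of 29 | O=C1/C=C(\C)CC[C@@H](C(C)(C)O)C/C=C(/C)CC[C@@H](OCc2ccc(OC)cc2)[C@](C)(OB(CC)CC)C1 | intermediate
31 | (1R,3Z,7R,8R,10S,11E)-7-(4-methoxybenzyloxy)cembra-3,11-diene-8,10,15-triol | O[C@@H]1/C=C(\C)CC[C@@H](C(C)(C)O)C/C=C(/C)CC[C@@H](OCc2ccc(OC)cc2)[C@](C)(O)C1 | intermediate
32 | (1R,3Z,7R,8R,10S,11E)-8,15-dihydroxy-7-(4-methoxybenzyloxy)cembra-3,11-dien-10-yl acetate | CC(=O)O[C@@H]1/C=C(\C)CC[C@@H](C(C)(C)O)C/C=C(/C)CC[C@@H](OCc2ccc(OC)cc2)[C@](C)(O)C1 | intermediate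
33 | (1R,3Z,7R,8R,10S,11E)-7,8,15-trihydroxycembra-3,11-dien-10-yl acetate | CC(=O)O[C@@H]1/C=C(\C)CC[C@@H](C(C)(C)O)C/C=C(/C)CC[C@@H](O)[C@](C)(O)C1 | intermediate
34 | 7-O-methanesulfonate of 33 | CC(=O)O[C@@H]1/C=C(\C)CC[C@@H](C(C)(C)O)C/C=C(/C)CC[C@@H](OS(C)(=O)=O)[C@](C)(O)C1 | intermediate
35 | (1R,3Z,7S,8R,10S,11E)-7,8-epoxy-15-hydroxycembra-3,11-dien-10-yl acetate | CC(=O)O[C@@H]1/C=C(\C)CC[C@@H](C(C)(C)O)C/C=C(/C)CC[C@@H]2O[C@]2(C)C1 | intermediate
36 | (1R,3Z,7S,8R,10S,11E)-7,8-epoxycembra-3,11-diene-10,15-diyl diacetate | CC(=O)O[C@@H]1/C=C(\C)CC[C@@H](C(C)(C)OC(C)=O)C/C=C(/C)CC[C@@H]2O[C@]2(C)C1 | target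

**Step count and risks**
Total step count: 21. Longest linear sequence: 18 steps (steps 4 to 11, then 12 to 21).

Steps most likely to fail:

1. Step 16. The samarium enolate may be protonated before it cyclises (plain dechlorination), may oligomerise, or the macrocyclic transition state may erode the chelation-controlled facial selectivity at C8. Fallback: from 27, reductive silylation with zinc dust and Me3SiCl (THF, TMEDA, 0 °C) would give the C9=C10 trimethylsilyl enol ether, silylated also at the C15 oxygen, bis(trimethylsilyl) compound F1. A chelation-controlled intramolecular Mukaiyama aldol of F1 (MgBr2·OEt2, CH2Cl2, −78 → 0 °C, high dilution; dilute HCl work-up removes both silyl groups) comes back to the route at 29.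

2. Step 15. The vinyllithium may abstract a proton from the α-chloro amide instead of adding to it (protodeiodination), or the strong base may attack other sites. Fallback: from 23, Stille coupling with tributyl(1-ethoxyvinyl)stannane (Pd(PPh3)4, toluene, 90 °C) would give 2-ethoxydiene F2. NBS in THF/H2O at 0 °C converts the enol ether into bromomethyl enone ketal F3, and 1 M HCl in THF hydrolyses the ketal to bromo diketone F4. F4 under the SmI2 conditions of step 16 gives the same samarium enolate 28, so the route is rejoined at 29.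

3. Step 17. Hydride may be delivered to the wrong face of C10, because the boron chelate of a tertiary carbinol has two competing half-chair conformers (C7 chain or methyl pseudo-equatorial). Fallback: from 29, catalyst-controlled reduction with (R)-2-methyl-CBS-oxazaborolidine and catecholborane (toluene, −78 °C), in which the alkenyl flank of C10 acts as the large group, should give 31 directly and returns to the route there. It makes no compound outside the list (entry F0).

Further compounds
F1 | step 16 | (3E,7R,9Z,13R)-13-(4-methoxybenzyloxy)-4,10-dimethyl-2-(trimethylsilyloxy)-7-[2-(trimethylsilyloxy)propan-2-yl]pentadeca-1,3,9-trien-14-one | C=C(O[Si](C)(C)C)/C=C(\C)CC[C@@H](C(C)(C)O[Si](C)(C)C)C/C=C(/C)CC[C@@H](OCc1ccc(OC)cc1)C(C)=O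
F2 | step 15 | (3R,5Z,9R)-3-[(E)-4-ethoxy-3-methylpenta-2,4-dienyl]... 2-ethoxydiene: (3R,5Z,9R)-3-[(3E)-5-ethoxy-4-methylhexa-3,5-dienyl]-10,10-dimethoxy-9-(4-methoxybenzyloxy)-2,6-dimethylundec-5-en-2-ol | C=C(OCC)/C=C(\C)CC[C@@H](C(C)(C)O)C/C=C(/C)CC[C@@H](OCc1ccc(OC)cc1)C(C)(OC)OC
F3 | step 15 | (3E,7R,9Z,13R)-1-bromo-7-(2-hydroxypropan-2-yl)-14,14-dimethoxy-13-(4-methoxybenzyloxy)-4,10-dimethylpentadeca-3,9-dien-2-one | BrCC(=O)/C=C(\C)CC[C@@H](C(C)(C)O)C/C=C(/C)CC[C@@H](OCc1ccc(OC)cc1)C(C)(OC)OC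
F4 | step 15 | (3E,7R,9Z,13R)-1-bromo-7-(2-hydroxypropan-2-yl)-13-(4-methoxybenzyloxy)-4,10-dimethylpentadeca-3,9-diene-2,14-dione | BrCC(=O)/C=C(\C)CC[C@@H](C(C)(C)O)C/C=C(/C)CC[C@@H](OCc1ccc(OC)cc1)C(C)=O
F0 | step 17 | none | none
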